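4 questions, a pair for each of alder and oak, and 2 earlier runs to answer them from.

| setting | spring | midnight | alder | oak |
|---|---|---|---|---|
| substrate | 0.050 M | 0.050 M | 0.050 M | 0.050 M |
| first nucleophile | 0.25 M | 0.25 M | 0.250 M | 0.250 M |
| second nucleophile | 0.033 M | 0.064 M | 0.0600 M | 0.0900 M |
| remark | run made earlier | run made earlier |  |  |
| time |  |  | 5.0 min | 5.0 min |

| run | time / min | target / % |
|---|---|---|
| spring | 0.417 | 46 |
| spring | 1.00 | 28 |
| spring | 2.00 | 12 |
| spring | 5.00 | 3 |
| midnight | 0.417 | 28 |
| midnight | 1.00 | 19 |
| midnight | 2.00 | 7 |
| midnight | 5.00 | 0 |

(each reading ± 2 percentage points)

* which of the two there is more of at the end, alder (target / other capture product)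
* which of the two there is more of at the end, oak (target / other capture product)
* target at the end, in percent of the substrate charged, alder
* target at the end, in percent of the substrate charged, oak



*What do the runs show first?*
Target falling from the first reading on: 0.849 /min in spring, 0.876 /min in midnight, though midnight has twice the [second nucleophile].

*And at zero time?*
Run back along those slopes, spring reads 65.5% target and midnight 40.3%. I take the rest of the substrate as other capture product.

*So what do you carry?*
The selectivity factor S, the rate of capture by the second nucleophile over the rate by the first, divided by [second nucleophile]/[first nucleophile]. Time drops out of that ratio. I use the mean [second nucleophile] during capture, the charge less half of what capture consumes, and hold [first nucleophile] at its charge. Spring gives 5.39, midnight 7.53.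

*Those disagree. Why trust either?*
Each leans on extrapolated readings with their scatter, so I commit to the mean, 6.46, as a reading.

*Your answer?*
Solving the same balance for other capture product gives 54.5% in alder and 65.5% in oak. The remainder, decaying at the mean 0.862 /min, leaves 0.610% and 0.462% target.

The forecast, by its own reckoning, names other capture product for alder and other capture product for oak, with target 0.7% (0% to 3%) and 0.5% (0% to 2.5%). Of the target's fall it says: “It is a separate first-order drain.”

The flask gives 0.618% target against 54.9% other capture product in alder, and 0.384% against 65.9% in oak.

    first nucleophile + target → over-reaction product (k = 0.0700 /M/s)
    first nucleophile → decomposition product (k = 2.30 × 10⁻⁶ /s)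
    substrate → intermediate (k = 0.130 /s)
    first nucleophile + intermediate → target (k = 13.0 /M/s)
    intermediate → decomposed reagent (k = 0.0150 /s)
    second nucleophile + intermediate → other capture product (k = 84.0 /M/s)

The largest single effect on alder's final target is the step from first nucleophile and target to over-reaction product: the alder run without it ends at 45.0% target. That step's half-life as charged in alder, 0.66 min, is short against 5.0 min. For the neighbour of oak with [second nucleophile] charged at 0.036 M, S gives 40.2% other capture product; at its end the computed flask holds 40.4%, beside 58.3% over-reaction product.

The data were generated by integration from invented constants; noise was put on by code.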